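**Plan**

Target numbering: ring C1 (bears the side chain), C2 (vinyl Br), C3 (CMe2), C4 (CHBr), C5, C6; side chain C1′ (CHCl), C2′ (CH2Br).
Retrosynthesis: the four C–halogen bonds are cut first (C2′–Br and C1′–Cl back to an oxirane, C4–Br to an alcohol, C2–Br to an enol triflate), then C1′–C2′ (ester homologation), and last the ring at C1–C2 and C3–C4. This leaves methyl isobutyrate (C2, C3, both methyls) and methyl 5-chloro-5-oxopentanoate (C4, C5, C6, C1, C1′).
Enabling feature: C4, C2 and C1′ are 1,3,5-related heteroatom-bearing carbons around the quaternary C3, a masked 2,4-dioxo ester. Because C3 carries no hydrogen, the isobutyrate enolate can be acylated only once and the Dieckmann closure can start only from C1.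
Forward: a one-pot Claisen acylation/Dieckmann condensation closes the only ring and sets nine of the ten carbons with all three oxygenation sites (step 1); then C2–Br (steps 2–3), C4–Br (steps 4–5) and the side chain (steps 6–9).
Stereochemistry: C4 comes from an (R)-CBS reduction to the (S)-alcohol and Appel inversion to (R)-Br. C1′ comes from an (R)-CBS reduction of the chloromethyl ketone, oxirane closure with retention and chloride opening at C1′ with inversion to (S).

Key step: step 1

Remark: metal enolates, alkoxides and borates of a product that last only until work-up are counted as that product; 5 is drawn as its diketo tautomer and is racemic at C1, a centre that is removed in step 2.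

**Route**

Step 1
Reactants: 1 methyl 2-methylpropanoate (methyl isobutyrate); 2 methyl 5-chloro-5-oxopentanoate
Product: 5 methyl 3,3-dimethyl-2,4-dioxocyclohexane-1-carboxylate, via lithium ester enolate 3 (not isolated), via acyclic keto diester 4 (not isolated)
Conditions: lithium diisopropylamide (1.05 equiv), THF, −78 °C; enolate added to 2 (1.0 equiv), THF, −78 °C; then potassium tert-butoxide (2.2 equiv), −78 °C to rt; cold 1 M HCl
Reagents that add atoms: none
Why: Crossed Claisen acylation then Dieckmann condensation in one flask: enolate 3 is C-acylated by the acid chloride of 2 (C3–C4 bond, keto diester 4), and potassium tert-butoxide then forms, reversibly, the ester enolate at the glutarate α-carbon (C1), which attacks the isobutyrate ester carbonyl (C1–C2 bond) and expels methoxide. The closest known reaction types are the acylation of α,α-disubstituted ester enolates with acid chlorides and the Dieckmann cyclisation of 2,2-dimethylheptanedioates to 3,3-dimethyl-2-oxocyclohexanecarboxylates. The six-membered ring closes in the 6-(enolexo)-exo-trig mode. The only new stereocentre, C1 of 5, is an enolisable position formed as a racemate and is erased in step 2, so no control is needed. The step needs a single acylation, one direction of ring closure and no retro-Claisen cleavage: the quaternary C3 has no hydrogen, so 3 reacts once and 4 cannot enolise between its ketone and ester; the ketone α-methylene (C5) could close only four-membered rings; and 5 is deprotonated at once to its β-keto ester enolate, which takes up the methoxide and makes the closure irreversible.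

Step 2
Reactants: 5 methyl 3,3-dimethyl-2,4-dioxocyclohexane-1-carboxylate
Product: 6 methyl 3,3-dimethyl-4-oxo-2-[(trifluoromethanesulfonyl)oxy]cyclohex-1-ene-1-carboxylate
Conditions: Tf2O (1.1 equiv), i-Pr2NEt (1.3 equiv), CH2Cl2, −78 °C to 0 °C
Reagents that add atoms: trifluoromethanesulfonic anhydride, O=S(=O)(OS(=O)(=O)C(F)(F)F)C(F)(F)F
Why: Enol triflate formation: only the β-keto ester is enolised by the amine base at −78 °C, and because C3 is quaternary the enol double bond can only be C1=C2, so O-sulfonylation fixes the position of the ring alkene and removes the racemic C1 centre while the isolated C4 ketone is untouched.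

Step 3
Reactants: 6 methyl 3,3-dimethyl-4-oxo-2-[(trifluoromethanesulfonyl)oxy]cyclohex-1-ene-1-carboxylate
Product: 7 methyl 2-bromo-3,3-dimethyl-4-oxocyclohex-1-ene-1-carboxylate
Conditions: Ni(cod)2 (10 mol %), LiBr (3 equiv), DMA/THF 1:3, 23 °C
Reagents that add atoms: lithium bromide, [Li+].[Br-]
Why: Nickel-catalysed halogenation of an enol triflate: zerovalent nickel inserts into the activated C2–OTf bond of the β-triflyloxy enoate, bromide replaces triflate on divalent nickel and C–Br reductive elimination releases the alkenyl bromide, under conditions that leave the ketone and the ester alone.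

Step 4
Reactants: 7 methyl 2-bromo-3,3-dimethyl-4-oxocyclohex-1-ene-1-carboxylate
Product: 8 methyl (4S)-2-bromo-4-hydroxy-3,3-dimethylcyclohex-1-ene-1-carboxylate
Conditions: (R)-2-methyl-CBS-oxazaborolidine (20 mol %), BH3·SMe2 (0.7 equiv), THF, −20 °C; MeOH quench
Reagents that add atoms: none
Why: Corey–Bakshi–Shibata reduction: the C4 ketone is flanked by the quaternary C3 (large group) and the C5 methylene (small group), so the (R)-catalyst should deliver hydride to the face that gives the (S)-alcohol (mirror image of the (S)-catalyst/pinacolone case, which gives the (R)-alcohol), while ester and alkenyl bromide do not react with borane at −20 °C.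

Step 5
Reactants: 8 methyl (4S)-2-bromo-4-hydroxy-3,3-dimethylcyclohex-1-ene-1-carboxylate
Product: 9 methyl (4R)-2,4-dibromo-3,3-dimethylcyclohex-1-ene-1-carboxylate
Conditions: PPh3 (2 equiv), CBr4 (2 equiv), toluene, 0 °C to 60 °C
Reagents that add atoms: carbon tetrabromide, BrC(Br)(Br)Br
Why: Appel reaction: bromide displaces the alkoxyphosphonium group in an SN2 step with inversion to set (4R); the neopentylic position reacts slowly, but ionisation with a 1,2-methyl shift is held back because the neighbouring alkene is an electron-poor β-bromo enoate that cannot stabilise a cation at C3.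

Step 6
Reactants: 9 methyl (4R)-2,4-dibromo-3,3-dimethylcyclohex-1-ene-1-carboxylate
Product: 11 2-chloro-1-[(4R)-2,4-dibromo-3,3-dimethylcyclohex-1-en-1-yl]ethan-1-one, via lithium hemiketal adduct 10 (not isolated)
Conditions: ICH2Cl (2.0 equiv), MeLi·LiBr (1.9 equiv, slow addition), THF, −78 °C; AcOH quench at −78 °C
Reagents that add atoms: chloroiodomethane, ClCI (delivered as chloromethyllithium, [Li]CCl, made in the flask)
Why: Chloromethyllithium homologation of an ester to an α-chloro ketone: iodine–lithium exchange of ICH2Cl is faster than attack of MeLi on the ester or exchange at either C–Br bond, the carbenoid adds once because the tetrahedral adduct 10 is stable at −78 °C, and the acidic quench releases the ketone without touching the C4 stereocentre.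

Step 7
Reactants: 11 2-chloro-1-[(4R)-2,4-dibromo-3,3-dimethylcyclohex-1-en-1-yl]ethan-1-one
Product: 13 (2R)-2-[(4R)-2,4-dibromo-3,3-dimethylcyclohex-1-en-1-yl]oxirane, via chlorohydrin 12 (not isolated)
Conditions: (R)-2-methyl-CBS-oxazaborolidine (20 mol %), BH3·SMe2 (0.7 equiv), THF, −20 °C; MeOH quench; then K2CO3 (3 equiv), MeOH, rt
Reagents that add atoms: none
Why: Corey–Bakshi–Shibata reduction followed by base-induced 3-exo-tet oxirane closure: the fully substituted bromoalkenyl group acts as the large and CH2Cl as the small substituent, so the (R)-catalyst should give the (1R)-chlorohydrin 12, whose alkoxide displaces chloride at C2′ and closes the (2R)-oxirane with retention at C1′.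

Step 8
Reactants: 13 (2R)-2-[(4R)-2,4-dibromo-3,3-dimethylcyclohex-1-en-1-yl]oxirane
Product: 14 (2S)-2-chloro-2-[(4R)-2,4-dibromo-3,3-dimethylcyclohex-1-en-1-yl]ethan-1-ol
Conditions: HCl (2 M in Et2O, 1.2 equiv), CH2Cl2, −40 °C to 0 °C
Reagents that add atoms: hydrogen chloride, Cl
Why: Acid-promoted ring opening of an alkenyl epoxide by chloride: in the protonated oxirane the allylic C1′–O bond is the weaker one, so chloride should attack C1′ from the rear with inversion to give the (S)-chloride and the primary alcohol, SN2′ opening being blocked by the fully substituted, bromine-bearing C2, and any product of terminal attack is chlorohydrin 12, which the base of step 7 returns to 13.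

Step 9
Reactants: 14 (2S)-2-chloro-2-[(4R)-2,4-dibromo-3,3-dimethylcyclohex-1-en-1-yl]ethan-1-ol
Product: 15 (4R)-2,4-dibromo-1-[(1S)-2-bromo-1-chloroethyl]-3,3-dimethylcyclohex-1-ene
Conditions: PPh3 (1.3 equiv), CBr4 (1.3 equiv), CH2Cl2, 0 °C
Reagents that add atoms: carbon tetrabromide, BrC(Br)(Br)Br
Why: Appel reaction at an unhindered primary alcohol: bromide displaces the alkoxyphosphonium group at C2′ at 0 °C without touching the C1′ stereocentre, a β-chlorine being a poor neighbouring group and the hindered allylic chloride and neopentylic bromide being inert under these neutral conditions.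

**Compound list**

1 | methyl 2-methylpropanoate | COC(=O)C(C)C | starting material
2 | methyl 5-chloro-5-oxopentanoate | COC(=O)CCCC(Cl)=O | starting material
3 | lithium 1-methoxy-2-methylprop-1-en-1-olate (lithium enolate of 1) | [Li+].[O-]C(OC)=C(C)C | intermediate (not isolated)
4 | dimethyl 2,2-dimethyl-3-oxoheptanedioate | COC(=O)CCCC(=O)C(C)(C)C(=O)OC | intermediate (not isolated)
5 | methyl 3,3-dimethyl-2,4-dioxocyclohexane-1-carboxylate (racemic at C1) | COC(=O)C1CCC(=O)C(C)(C)C1=O | intermediate
6 | methyl 3,3-dimethyl-4-oxo-2-[(trifluoromethanesulfonyl)oxy]cyclohex-1-ene-1-carboxylate | COC(=O)C1=C(OS(=O)(=O)C(F)(F)F)C(C)(C)C(=O)CC1 | intermediate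
7 | methyl 2-bromo-3,3-dimethyl-4-oxocyclohex-1-ene-1-carboxylate | COC(=O)C1=C(Br)C(C)(C)C(=O)CC1 | intermediate
8 | methyl (4S)-2-bromo-4-hydroxy-3,3-dimethylcyclohex-1-ene-1-carboxylate | COC(=O)C1=C(Br)C(C)(C)[C@@H](O)CC1 | intermediate
9 | methyl (4R)-2,4-dibromo-3,3-dimethylcyclohex-1-ene-1-carboxylate | COC(=O)C1=C(Br)C(C)(C)[C@H](Br)CC1 | intermediate
10 | lithium 2-chloro-1-[(4R)-2,4-dibromo-3,3-dimethylcyclohex-1-en-1-yl]-1-methoxyethan-1-olate (both epimers at the hemiketal carbon) | [Li+].[O-]C(CCl)(OC)C1=C(Br)C(C)(C)[C@H](Br)CC1 | intermediate (not isolated)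
11 | 2-chloro-1-[(4R)-2,4-dibromo-3,3-dimethylcyclohex-1-en-1-yl]ethan-1-one | ClCC(=O)C1=C(Br)C(C)(C)[C@H](Br)CC1 | intermediate
12 | (1R)-2-chloro-1-[(4R)-2,4-dibromo-3,3-dimethylcyclohex-1-en-1-yl]ethan-1-ol | O[C@@H](CCl)C1=C(Br)C(C)(C)[C@H](Br)CC1 | intermediate (not isolated)
13 | (2R)-2-[(4R)-2,4-dibromo-3,3-dimethylcyclohex-1-en-1-yl]oxirane | C1O[C@@H]1C2=C(Br)C(C)(C)[C@H](Br)CC2 | intermediate
14 | (2S)-2-chloro-2-[(4R)-2,4-dibromo-3,3-dimethylcyclohex-1-en-1-yl]ethan-1-ol | OC[C@@H](Cl)C1=C(Br)C(C)(C)[C@H](Br)CC1 | intermediate
15 | (4R)-2,4-dibromo-1-[(1S)-2-bromo-1-chloroethyl]-3,3-dimethylcyclohex-1-ene | CC1(C)C(Br)=C([C@H](Cl)CBr)CC[C@H]1Br | target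

**Summary**

Total step count: 9. Longest linear sequence: 9 steps (the route is fully linear from 1 and 2).

Steps most likely to fail:

1. Step 5. The substitution at the neopentylic carbinol may be outrun by elimination towards C5 or by ionisation with a 1,2-methyl shift, or may not proceed at a useful rate. Fallback, which separates activation from substitution: setting out from 8, Tf2O and pyridine in CH2Cl2 at −30 °C should give methyl (4S)-2-bromo-3,3-dimethyl-4-[(trifluoromethanesulfonyl)oxy]cyclohex-1-ene-1-carboxylate F1. This much better nucleofuge should then be displaced with inversion by Bu4NBr in toluene at 0 °C to rt, which comes back to the route at 9.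

2. Step 8. Chloride may attack the terminal instead of the allylic oxirane carbon, or the opening may take on SN1 character and erode the configuration at C1′. Fallback, which moves the C–Cl bond formation to an SN2 displacement next to a non-participating ether: setting out from 13, 4-methoxyphenol and Cs2CO3 in DMF at 50 °C should open the oxirane at the terminal carbon with retention at C1′ to give (1R)-1-[(4R)-2,4-dibromo-3,3-dimethylcyclohex-1-en-1-yl]-2-(4-methoxyphenoxy)ethan-1-ol F2. PPh3 and N-chlorosuccinimide in THF at 0 °C should then replace the hydroxyl by chloride with inversion to give 1-{(2S)-2-chloro-2-[(4R)-2,4-dibromo-3,3-dimethylcyclohex-1-en-1-yl]ethoxy}-4-methoxybenzene F3. Removal of the aryl group with (NH4)2Ce(NO3)6 in MeCN–H2O at 0 °C comes back to the route at 14.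

3. Step 6. The short-lived carbenoid may decompose before it adds to the shielded, twisted ester, and halogen–lithium exchange or elimination at C4–Br may compete. Fallback, which replaces acyl substitution at the hindered ester by addition to an aldehyde: setting out from 9, i-Bu2AlH in CH2Cl2 at −78 °C should give [(4R)-2,4-dibromo-3,3-dimethylcyclohex-1-en-1-yl]methanol F4, and MnO2 in CH2Cl2 should oxidise it to (4R)-2,4-dibromo-3,3-dimethylcyclohex-1-ene-1-carbaldehyde F5. Chloromethyllithium (ICH2Cl, MeLi·LiBr, THF, −78 °C, cold AcOH quench) should add to the aldehyde to give 2-chloro-1-[(4R)-2,4-dibromo-3,3-dimethylcyclohex-1-en-1-yl]ethan-1-ol F6 as a mixture of carbinol epimers. Dess–Martin oxidation of this mixture comes back to the route at 11.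

**Further compounds**

F1 | step 5 | methyl (4S)-2-bromo-3,3-dimethyl-4-[(trifluoromethanesulfonyl)oxy]cyclohex-1-ene-1-carboxylate | COC(=O)C1=C(Br)C(C)(C)[C@@H](OS(=O)(=O)C(F)(F)F)CC1
F2 | step 8 | (1R)-1-[(4R)-2,4-dibromo-3,3-dimethylcyclohex-1-en-1-yl]-2-(4-methoxyphenoxy)ethan-1-ol | COc1ccc(OC[C@H](O)C2=C(Br)C(C)(C)[C@H](Br)CC2)cc1
F3 | step 8 | 1-{(2S)-2-chloro-2-[(4R)-2,4-dibromo-3,3-dimethylcyclohex-1-en-1-yl]ethoxy}-4-methoxybenzene | COc1ccc(OC[C@@H](Cl)C2=C(Br)C(C)(C)[C@H](Br)CC2)cc1
F4 | step 6 | [(4R)-2,4-dibromo-3,3-dimethylcyclohex-1-en-1-yl]methanol | OCC1=C(Br)C(C)(C)[C@H](Br)CC1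
F5 | step 6 | (4R)-2,4-dibromo-3,3-dimethylcyclohex-1-ene-1-carbaldehyde | O=CC1=C(Br)C(C)(C)[C@H](Br)CC1
F6 | step 6 | 2-chloro-1-[(4R)-2,4-dibromo-3,3-dimethylcyclohex-1-en-1-yl]ethan-1-ol (both carbinol epimers) | OC(CCl)C1=C(Br)C(C)(C)[C@H](Br)CC1
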